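**Retrosynthetic overview**
1. Target 31 comes from 30 by one-pot removal of six MOM (methoxymethyl) ethers and one aryl acetate.
2. The cyclohexenyl–aryl bond of 30 comes from a palladium-catalysed, stereoinvertive decarboxylative allyl–aryl coupling of the cis allylic 2,6-dialkoxybenzoate 29 (the ester carbon leaves as CO2).
3. The cyclohexene, the only ring formed, comes from an enantioselective endo Diels–Alder reaction of 2′-hydroxychalcone 13 with dienyl benzoate 27.
4. 13 comes from aldol condensation of ketone 9 (two directed lithiations of resorcinol bis-MOM ether) with aldehyde 12; 27 comes from the prenal dienolate and acid 23 (palladium-catalysed carbonylation of iodochalcone 22).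
5. Every arene comes from resorcinol or 4-bromophenol; the five-carbon units come from prenyl bromide and prenal.

The enantiomer of VANOL (3,3′-diphenyl-[2,2′-binaphthalene]-1,1′-diol) that gives the (5R,6S) series in step 16 is identified from the first run, and the route is written for it.

**Route**

Step 1
Reactants: 1 resorcinol
Product: 2 1,3-bis(methoxymethoxy)benzene
Conditions: NaH (2.4 equiv), MOMCl (2.4 equiv), DMF, 0 °C to rt
Reagents that add atoms: chloromethyl methyl ether (MOMCl), COCCl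
Why: Williamson O-alkylation of both sodium phenoxides gives the bis-acetal, which also directs the two later lithiations.

Step 2
Reactants: 2 1,3-bis(methoxymethoxy)benzene; 3 prenyl bromide (1-bromo-3-methylbut-2-ene)
Product: 5 1,3-bis(methoxymethoxy)-2-(3-methylbut-2-en-1-yl)benzene, via aryllithium 4 (not isolated)
Conditions: n-BuLi (1.1 equiv), THF, 0 °C to rt, 1 h; then CuBr·SMe2 (10 mol%), 3 (1.2 equiv), −78 °C to rt
Reagents that add atoms: none
Why: Directed ortho-metalation occurs at C-2 between the two chelating OMOM groups, and the copper-relayed aryl anion is alkylated at the primary carbon of prenyl bromide without allylic transposition.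

Step 3
Reactants: 5 1,3-bis(methoxymethoxy)-2-(3-methylbut-2-en-1-yl)benzene; 6 N-methoxy-N-methylacetamide
Product: 8 1-[2,4-bis(methoxymethoxy)-3-(3-methylbut-2-en-1-yl)phenyl]ethan-1-one, via aryllithium 7 (not isolated)
Conditions: n-BuLi (1.2 equiv), TMEDA (1.2 equiv), THF, −20 to 0 °C, 1 h; then 6 (1.5 equiv), −78 to 0 °C; aq. NH4Cl
Reagents that add atoms: none
Why: A second directed ortho-metalation next to one OMOM group (the two open ortho sites are equivalent) is followed by Weinreb amide acylation, whose chelated tetrahedral adduct prevents over-addition.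

Step 4
Reactants: 8 1-[2,4-bis(methoxymethoxy)-3-(3-methylbut-2-en-1-yl)phenyl]ethan-1-one
Product: 9 1-[2-hydroxy-4-(methoxymethoxy)-3-(3-methylbut-2-en-1-yl)phenyl]ethan-1-one
Conditions: p-TsOH·H2O (10 mol%), MeOH, 0 °C to rt, stopped at mono-cleavage
Reagents that add atoms: none
Why: Acid-catalysed acetal exchange cleaves the MOM group flanked by the acetyl fastest (carbonyl-assisted protonation, product locked in a hydrogen bond), so the 4-OMOM group and the prenyl group survive.

Step 5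
Reactants: 1 resorcinol
Product: 11 2,4-dihydroxybenzaldehyde, via iminium chloride 10 (not isolated)
Conditions: POCl3 (1.1 equiv), DMF (1.3 equiv), MeCN, −15 °C to rt; then H2O, 50 °C
Reagents that add atoms: N,N-dimethylformamide, CN(C)C=O
Why: Vilsmeier–Haack formylation attacks the position para to one hydroxyl and ortho to the other, and hydrolysis of the iminium salt frees the aldehyde.

Step 6
Reactants: 11 2,4-dihydroxybenzaldehyde
Product: 12 2,4-bis(methoxymethoxy)benzaldehyde
Conditions: NaH (2.4 equiv), MOMCl (2.4 equiv), DMF, 0 °C to rt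
Reagents that add atoms: chloromethyl methyl ether (MOMCl), COCCl
Why: Williamson O-alkylation of both phenoxides; the aldehyde has no enolisable hydrogen.

Step 7
Reactants: 9 1-[2-hydroxy-4-(methoxymethoxy)-3-(3-methylbut-2-en-1-yl)phenyl]ethan-1-one; 12 2,4-bis(methoxymethoxy)benzaldehyde
Product: 13 (2E)-3-[2,4-bis(methoxymethoxy)phenyl]-1-[2-hydroxy-4-(methoxymethoxy)-3-(3-methylbut-2-en-1-yl)phenyl]prop-2-en-1-one
Conditions: KOH (50% aq., 5 equiv), EtOH, rt, 24–36 h; aq. NH4Cl
Reagents that add atoms: none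
Why: Claisen–Schmidt aldol condensation of the methyl ketone with the non-enolisable aldehyde gives the E-enone by E1cB dehydration, and flavanone closure is slow at room temperature.

Step 8
Reactants: 1 resorcinol; 14 acetic acid
Product: 15 1-(2,4-dihydroxyphenyl)ethan-1-one
Conditions: ZnCl2 (1.2 equiv), AcOH (reactant and solvent), 140 °C, 1 h
Reagents that add atoms: none
Why: Nencki reaction (Friedel–Crafts C-acylation) places the acetyl group para to one hydroxyl and ortho to the other.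

Step 9
Reactants: 15 1-(2,4-dihydroxyphenyl)ethan-1-one
Product: 16 1-(2,4-dihydroxy-3-iodophenyl)ethan-1-one
Conditions: I2 (0.4 equiv), HIO3 (0.2 equiv), EtOH–H2O, rt
Reagents that add atoms: iodine, II; iodic acid, OI(=O)=O
Why: Oxidative electrophilic aromatic iodination goes to C-3 between the two hydroxyls, the established site for this ketone, and iodic acid returns all iodide to the electrophile.

Step 10
Reactants: 16 1-(2,4-dihydroxy-3-iodophenyl)ethan-1-one
Product: 17 1-[3-iodo-2,4-bis(methoxymethoxy)phenyl]ethan-1-one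
Conditions: NaH (2.3 equiv), MOMCl (2.4 equiv), DMF, 0 °C
Reagents that add atoms: chloromethyl methyl ether (MOMCl), COCCl
Why: Williamson O-alkylation; the phenols are far more acidic than the methyl ketone, so slightly over two equivalents of base alkylate oxygen only.

Step 11
Reactants: 18 4-bromophenol
Product: 19 1-bromo-4-(methoxymethoxy)benzene
Conditions: NaH (1.2 equiv), MOMCl (1.2 equiv), DMF, 0 °C to rt
Reagents that add atoms: chloromethyl methyl ether (MOMCl), COCCl
Why: Williamson O-alkylation of the phenoxide.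

Step 12
Reactants: 19 1-bromo-4-(methoxymethoxy)benzene
Product: 21 4-(methoxymethoxy)benzaldehyde, via aryllithium 20 (not isolated)
Conditions: n-BuLi (1.05 equiv), THF, −78 °C; then DMF (1.5 equiv), −78 °C to rt; aq. NH4Cl
Reagents that add atoms: N,N-dimethylformamide, CN(C)C=O
Why: Bromine–lithium exchange followed by formylation of the aryllithium with DMF (Bouveault formylation).

Step 13
Reactants: 17 1-[3-iodo-2,4-bis(methoxymethoxy)phenyl]ethan-1-one; 21 4-(methoxymethoxy)benzaldehyde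
Product: 22 (2E)-1-[3-iodo-2,4-bis(methoxymethoxy)phenyl]-3-[4-(methoxymethoxy)phenyl]prop-2-en-1-one
Conditions: KOH (50% aq., 4 equiv), EtOH, rt, 24 h; aq. NH4Cl
Reagents that add atoms: none
Why: Claisen–Schmidt aldol condensation gives the E-chalcone; the aryl iodide and MOM ethers are inert to aqueous base at room temperature.

Step 14
Reactants: 22 (2E)-1-[3-iodo-2,4-bis(methoxymethoxy)phenyl]-3-[4-(methoxymethoxy)phenyl]prop-2-en-1-one
Product: 23 2,6-bis(methoxymethoxy)-3-{(2E)-3-[4-(methoxymethoxy)phenyl]prop-2-enoyl}benzoic acid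
Conditions: Pd(OAc)2 (5 mol%), Xantphos (6 mol%), CO (1 atm), K2CO3 (2 equiv), H2O (10 equiv), 1,4-dioxane, 80 °C; then aq. citric acid to pH 4 at 0 °C
Reagents that add atoms: carbon monoxide, [C-]#[O+]; water, O
Why: Palladium-catalysed hydroxycarbonylation (oxidative addition of zerovalent palladium to the C–I bond, CO insertion, hydrolysis of the acyl palladium) puts the carboxyl group on the carbon between the two oxygens.

Step 15
Reactants: 23 2,6-bis(methoxymethoxy)-3-{(2E)-3-[4-(methoxymethoxy)phenyl]prop-2-enoyl}benzoic acid; 24 prenal (3-methylbut-2-enal)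
Product: 27 (1E)-3-methylbuta-1,3-dien-1-yl 2,6-bis(methoxymethoxy)-3-{(2E)-3-[4-(methoxymethoxy)phenyl]prop-2-enoyl}benzoate, via acyl fluoride 25 (not isolated), via potassium dienolate 26 (not isolated)
Conditions: 23, cyanuric fluoride (0.4 equiv), pyridine (1 equiv), CH2Cl2, −10 °C to rt, filtered; separately 24 (1.3 equiv), KOtBu (1.25 equiv), THF, −78 °C, 30 min; then 25 in THF, −78 to −40 °C
Reagents that add atoms: none
Why: Neutral acyl fluoride formation spares the MOM ethers, γ-deprotonation of s-trans prenal gives the E-dienolate, and the hard acyl fluoride acylates it on oxygen (enolate O-acylation) faster than it adds to the chalcone.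

Step 16
Reactants: 13 (2E)-3-[2,4-bis(methoxymethoxy)phenyl]-1-[2-hydroxy-4-(methoxymethoxy)-3-(3-methylbut-2-en-1-yl)phenyl]prop-2-en-1-one; 27 (1E)-3-methylbuta-1,3-dien-1-yl 2,6-bis(methoxymethoxy)-3-{(2E)-3-[4-(methoxymethoxy)phenyl]prop-2-enoyl}benzoate
Product: 28 (1R,5R,6S)-5-[2,4-bis(methoxymethoxy)phenyl]-6-[2-hydroxy-4-(methoxymethoxy)-3-(3-methylbut-2-en-1-yl)benzoyl]-3-methylcyclohex-2-en-1-yl 2,6-bis(methoxymethoxy)-3-{(2E)-3-[4-(methoxymethoxy)phenyl]prop-2-enoyl}benzoate
Conditions: VANOL (20 mol%, as whichever enantiomer delivers the drawn configuration), B(OPh)3 (20 mol%), 4 Å MS, 27 (1.5 equiv), PhCF3, rt to 40 °C, 48 h; neutral silica, minor exo isomer removed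
Reagents that add atoms: none
Why: In this borate-catalysed asymmetric Diels–Alder reaction only the 2′-hydroxy ketone of 13 chelates boron (the chalcone in 27 is MOM-capped and stays inert), the 1-acyloxy-3-methyl diene adds with ortho/para regiochemistry, the E-enone fixes C-5/C-6 trans, the endo transition state puts the ester oxygen at C-1 cis to the aroyl group, and the ligand shields one enone face to set (1R,5R,6S).

Step 17
Reactants: 28 (1R,5R,6S)-5-[2,4-bis(methoxymethoxy)phenyl]-6-[2-hydroxy-4-(methoxymethoxy)-3-(3-methylbut-2-en-1-yl)benzoyl]-3-methylcyclohex-2-en-1-yl 2,6-bis(methoxymethoxy)-3-{(2E)-3-[4-(methoxymethoxy)phenyl]prop-2-enoyl}benzoate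
Product: 29 (1R,5R,6S)-6-[2-acetoxy-4-(methoxymethoxy)-3-(3-methylbut-2-en-1-yl)benzoyl]-5-[2,4-bis(methoxymethoxy)phenyl]-3-methylcyclohex-2-en-1-yl 2,6-bis(methoxymethoxy)-3-{(2E)-3-[4-(methoxymethoxy)phenyl]prop-2-enoyl}benzoate
Conditions: Ac2O (2 equiv), pyridine (4 equiv), DMAP (5 mol%), CH2Cl2, 0 °C
Reagents that add atoms: acetic anhydride, CC(=O)OC(C)=O
Why: Nucleophile-catalysed O-acetylation masks the acidic chelated phenol (a proton source and competing nucleophile in the next step) under conditions too weakly basic for E1cB loss of the β-aroyloxy group or epimerisation at C-6.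

Step 18
Reactants: 29 (1R,5R,6S)-6-[2-acetoxy-4-(methoxymethoxy)-3-(3-methylbut-2-en-1-yl)benzoyl]-5-[2,4-bis(methoxymethoxy)phenyl]-3-methylcyclohex-2-en-1-yl 2,6-bis(methoxymethoxy)-3-{(2E)-3-[4-(methoxymethoxy)phenyl]prop-2-enoyl}benzoate
Product: 30 (2E)-1-{3-[(1S,5R,6S)-6-[2-acetoxy-4-(methoxymethoxy)-3-(3-methylbut-2-en-1-yl)benzoyl]-5-[2,4-bis(methoxymethoxy)phenyl]-3-methylcyclohex-2-en-1-yl]-2,4-bis(methoxymethoxy)phenyl}-3-[4-(methoxymethoxy)phenyl]prop-2-en-1-one
Conditions: Pd2(dba)3 (5 mol%), P(2-furyl)3 (20 mol%), 4 Å MS, DMSO–toluene (1:9), 80 °C, argon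
Reagents that add atoms: none
Why: Proposed new method: a stereoinvertive intramolecular decarboxylative allyl–aryl coupling in which zerovalent palladium ionises the allylic C–O bond anti to the benzoate to give an η3-cyclohexenyl divalent palladium carboxylate, the twisted electron-rich 2,6-dialkoxybenzoate then loses CO2 at the electrophilic metal (ipso-palladation, as in decarboxylative Heck reactions of 2,6-dialkoxybenzoic acids), and C–C reductive elimination delivers the aryl group from the metal face to the secondary allyl terminus rather than the methyl-bearing one, so the new C-1 stereocentre is set (1S) trans to the aroyl group by net inversion; the closest known reaction type is the palladium-catalysed decarboxylative allylation of allyl esters (enolate-type and electron-poor arene carboxylates), which has not been shown for dialkoxybenzoates or with stereochemical transfer on a substituted cyclohexenyl ester.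

Step 19
Reactants: 30 (2E)-1-{3-[(1S,5R,6S)-6-[2-acetoxy-4-(methoxymethoxy)-3-(3-methylbut-2-en-1-yl)benzoyl]-5-[2,4-bis(methoxymethoxy)phenyl]-3-methylcyclohex-2-en-1-yl]-2,4-bis(methoxymethoxy)phenyl}-3-[4-(methoxymethoxy)phenyl]prop-2-en-1-one
Product: 31 (2E)-1-{3-[(1S,5R,6S)-6-[2,4-dihydroxy-3-(3-methylbut-2-en-1-yl)benzoyl]-5-(2,4-dihydroxyphenyl)-3-methylcyclohex-2-en-1-yl]-2,4-dihydroxyphenyl}-3-(4-hydroxyphenyl)prop-2-en-1-one
Conditions: HCl (3 M aq.)–MeOH (1:6), 40 °C, 4–6 h, argon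
Reagents that add atoms: none
Why: Acid-catalysed acetal exchange removes the six MOM groups as dimethoxymethane and transesterifies the aryl acetate, while the mild temperature spares the prenyl group and the all-equatorial trans,trans stereotriad has no driving force to epimerise.

**Compound list**
1 | resorcinol | Oc1cccc(O)c1 | starting material
2 | 1,3-bis(methoxymethoxy)benzene | COCOc1cccc(OCOC)c1 | intermediate
3 | prenyl bromide (1-bromo-3-methylbut-2-ene) | CC(C)=CCBr | starting material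
4 | [2,6-bis(methoxymethoxy)phenyl]lithium | [Li]c1c(OCOC)cccc1OCOC | intermediate
5 | 1,3-bis(methoxymethoxy)-2-(3-methylbut-2-en-1-yl)benzene | CC(C)=CCc1c(OCOC)cccc1OCOC | intermediate
6 | N-methoxy-N-methylacetamide | CON(C)C(C)=O | starting material
7 | [2,4-bis(methoxymethoxy)-3-(3-methylbut-2-en-1-yl)phenyl]lithium | CC(C)=CCc1c(OCOC)ccc([Li])c1OCOC | intermediate
8 | 1-[2,4-bis(methoxymethoxy)-3-(3-methylbut-2-en-1-yl)phenyl]ethan-1-one | CC(C)=CCc1c(OCOC)ccc(C(C)=O)c1OCOC | intermediate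
9 | 1-[2-hydroxy-4-(methoxymethoxy)-3-(3-methylbut-2-en-1-yl)phenyl]ethan-1-one | CC(C)=CCc1c(OCOC)ccc(C(C)=O)c1O | intermediate
10 | (2,4-dihydroxybenzylidene)dimethyliminium chloride | C[N+](C)=Cc1ccc(O)cc1O.[Cl-] | intermediate
11 | 2,4-dihydroxybenzaldehyde | O=Cc1ccc(O)cc1O | intermediate
12 | 2,4-bis(methoxymethoxy)benzaldehyde | COCOc1ccc(C=O)c(OCOC)c1 | intermediate
13 | (2E)-3-[2,4-bis(methoxymethoxy)phenyl]-1-[2-hydroxy-4-(methoxymethoxy)-3-(3-methylbut-2-en-1-yl)phenyl]prop-2-en-1-one | CC(C)=CCc1c(OCOC)ccc(C(=O)/C=C/c2ccc(OCOC)cc2OCOC)c1O | intermediate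
14 | acetic acid | CC(=O)O | starting material
15 | 1-(2,4-dihydroxyphenyl)ethan-1-one | CC(=O)c1ccc(O)cc1O | intermediate
16 | 1-(2,4-dihydroxy-3-iodophenyl)ethan-1-one | CC(=O)c1ccc(O)c(I)c1O | intermediate
17 | 1-[3-iodo-2,4-bis(methoxymethoxy)phenyl]ethan-1-one | CC(=O)c1ccc(OCOC)c(I)c1OCOC | intermediate
18 | 4-bromophenol | Oc1ccc(Br)cc1 | starting material
19 | 1-bromo-4-(methoxymethoxy)benzene | COCOc1ccc(Br)cc1 | intermediate
20 | [4-(methoxymethoxy)phenyl]lithium | [Li]c1ccc(OCOC)cc1 | intermediate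
21 | 4-(methoxymethoxy)benzaldehyde | COCOc1ccc(C=O)cc1 | intermediate
22 | (2E)-1-[3-iodo-2,4-bis(methoxymethoxy)phenyl]-3-[4-(methoxymethoxy)phenyl]prop-2-en-1-one | COCOc1ccc(/C=C/C(=O)c2ccc(OCOC)c(I)c2OCOC)cc1 | intermediate
23 | 2,6-bis(methoxymethoxy)-3-{(2E)-3-[4-(methoxymethoxy)phenyl]prop-2-enoyl}benzoic acid | COCOc1ccc(/C=C/C(=O)c2ccc(OCOC)c(C(=O)O)c2OCOC)cc1 | intermediate
24 | prenal (3-methylbut-2-enal) | CC(C)=CC=O | starting material
25 | 2,6-bis(methoxymethoxy)-3-{(2E)-3-[4-(methoxymethoxy)phenyl]prop-2-enoyl}benzoyl fluoride | COCOc1ccc(/C=C/C(=O)c2ccc(OCOC)c(C(F)=O)c2OCOC)cc1 | intermediate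
26 | potassium (1E)-3-methylbuta-1,3-dien-1-olate | C=C(C)/C=C/[O-].[K+] | intermediate
27 | (1E)-3-methylbuta-1,3-dien-1-yl 2,6-bis(methoxymethoxy)-3-{(2E)-3-[4-(methoxymethoxy)phenyl]prop-2-enoyl}benzoate | C=C(C)/C=C/OC(=O)c1c(OCOC)ccc(C(=O)/C=C/c2ccc(OCOC)cc2)c1OCOC | intermediate
28 | (1R,5R,6S)-5-[2,4-bis(methoxymethoxy)phenyl]-6-[2-hydroxy-4-(methoxymethoxy)-3-(3-methylbut-2-en-1-yl)benzoyl]-3-methylcyclohex-2-en-1-yl 2,6-bis(methoxymethoxy)-3-{(2E)-3-[4-(methoxymethoxy)phenyl]prop-2-enoyl}benzoate (ester oxygen cis to aroyl; aroyl trans to aryl) | CC(C)=CCc1c(OCOC)ccc(C(=O)[C@@H]2[C@H](OC(=O)c3c(OCOC)ccc(C(=O)/C=C/c4ccc(OCOC)cc4)c3OCOC)C=C(C)C[C@H]2c2ccc(OCOC)cc2OCOC)c1O | intermediate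
29 | (1R,5R,6S)-6-[2-acetoxy-4-(methoxymethoxy)-3-(3-methylbut-2-en-1-yl)benzoyl]-5-[2,4-bis(methoxymethoxy)phenyl]-3-methylcyclohex-2-en-1-yl 2,6-bis(methoxymethoxy)-3-{(2E)-3-[4-(methoxymethoxy)phenyl]prop-2-enoyl}benzoate | CC(C)=CCc1c(OCOC)ccc(C(=O)[C@@H]2[C@H](OC(=O)c3c(OCOC)ccc(C(=O)/C=C/c4ccc(OCOC)cc4)c3OCOC)C=C(C)C[C@H]2c2ccc(OCOC)cc2OCOC)c1OC(C)=O | intermediate
30 | (2E)-1-{3-[(1S,5R,6S)-6-[2-acetoxy-4-(methoxymethoxy)-3-(3-methylbut-2-en-1-yl)benzoyl]-5-[2,4-bis(methoxymethoxy)phenyl]-3-methylcyclohex-2-en-1-yl]-2,4-bis(methoxymethoxy)phenyl}-3-[4-(methoxymethoxy)phenyl]prop-2-en-1-one (all-trans) | CC(C)=CCc1c(OCOC)ccc(C(=O)[C@@H]2[C@@H](c3c(OCOC)ccc(C(=O)/C=C/c4ccc(OCOC)cc4)c3OCOC)C=C(C)C[C@H]2c2ccc(OCOC)cc2OCOC)c1OC(C)=O | intermediate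
31 | (2E)-1-{3-[(1S,5R,6S)-6-[2,4-dihydroxy-3-(3-methylbut-2-en-1-yl)benzoyl]-5-(2,4-dihydroxyphenyl)-3-methylcyclohex-2-en-1-yl]-2,4-dihydroxyphenyl}-3-(4-hydroxyphenyl)prop-2-en-1-one (CNP0283121.2) | CC(C)=CCc1c(O)ccc(C(=O)[C@@H]2[C@@H](c3c(O)ccc(C(=O)/C=C/c4ccc(O)cc4)c3O)C=C(C)C[C@H]2c2ccc(O)cc2O)c1O | target

**Step count and risks**
Total steps: 19. Longest linear sequence: 10 steps (8, 9, 10, 13, 14, 15, 16, 17, 18, 19); the dienophile arm (steps 1–4 and 7) and the two aldehyde arms (steps 5–6 and 11–12) run in parallel.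

Most likely to fail:

Step 18 (the proposed coupling). Decarboxylation may be slower than β-hydride loss from the allyl palladium species (diene formation) or protodecarboxylation. The fallback is known chemistry; it sets out from iodochalcone 22 and dienophile 13 and comes back at target 31. 2-Methylbut-1-en-3-yne is hydroborated with pinacolborane (Cp2Zr(H)Cl 5 mol%, Et3N, rt) to (E)-4,4,5,5-tetramethyl-2-(3-methylbuta-1,3-dien-1-yl)-1,3,2-dioxaborolane F1. Suzuki–Miyaura coupling of 22 with F1 (Pd(dppf)Cl2, K3PO4, dioxane–H2O, 80 °C) gives (2E)-1-{2,4-bis(methoxymethoxy)-3-[(1E)-3-methylbuta-1,3-dien-1-yl]phenyl}-3-[4-(methoxymethoxy)phenyl]prop-2-en-1-one F5. The B(OPh)3/VANOL-promoted Diels–Alder reaction of 13 with F5, using the ligand enantiomer that delivers the (5R,6S) series, then gives, after separation from the endo isomer, the exo all-trans adduct (2E)-1-{3-[(1S,5R,6S)-5-[2,4-bis(methoxymethoxy)phenyl]-6-[2-hydroxy-4-(methoxymethoxy)-3-(3-methylbut-2-en-1-yl)benzoyl]-3-methylcyclohex-2-en-1-yl]-2,4-bis(methoxymethoxy)phenyl}-3-[4-(methoxymethoxy)phenyl]prop-2-en-1-one F6, which is deprotected under the conditions of step 19 to 31.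

Step 16 (cycloaddition with the ester-bearing diene). The dienyl benzoate may be too unreactive, or the β-aroyloxy ketone may ionise or eliminate on the Lewis acid. The fallback sets out from 13 and prenal 24 and comes back at 28; the ester bond is made after the ring instead of being carried through the cycloaddition. Prenal is silylated (TBSOTf, Et3N, Et2O, 0 °C) to the more electron-rich diene tert-butyldimethyl{[(1E)-3-methylbuta-1,3-dien-1-yl]oxy}silane F2. The same borate-catalysed endo cycloaddition with 13 gives the silyl ether [(1S,2R,6R)-6-[2,4-bis(methoxymethoxy)phenyl]-2-{[tert-butyl(dimethyl)silyl]oxy}-4-methylcyclohex-3-en-1-yl][2-hydroxy-4-(methoxymethoxy)-3-(3-methylbut-2-en-1-yl)phenyl]methanone F3. Buffered HF·pyridine (THF, 0 °C) frees the cis allylic alcohol [(1S,2R,6R)-6-[2,4-bis(methoxymethoxy)phenyl]-2-hydroxy-4-methylcyclohex-3-en-1-yl][2-hydroxy-4-(methoxymethoxy)-3-(3-methylbut-2-en-1-yl)phenyl]methanone F4, and O-acylation of F4 with acyl fluoride 25 (made from 23 as in step 15; DMAP, CH2Cl2, 0 °C) gives 28.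

Step 15 (dienolate O-acylation with a hindered acyl fluoride that also carries an enone). C-acylation, Michael addition or poor E/Z control may intervene. The fallback sets out from acid 23 and comes back at 27. 2-Methylbut-1-en-3-yne is hydroborated with pinacolborane (Cp2Zr(H)Cl 5 mol%, Et3N, rt; syn addition fixes the E geometry) to (E)-4,4,5,5-tetramethyl-2-(3-methylbuta-1,3-dien-1-yl)-1,3,2-dioxaborolane F1. Acid 23 is then O-alkenylated with F1 in a copper-mediated oxidative coupling of Chan–Lam type (Cu(OAc)2, Et3N, 4 Å MS, air, CH2Cl2, rt), which transfers the dienyl group with retention of geometry and gives 27.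

**Further compounds**
F1 | step 15 | (E)-4,4,5,5-tetramethyl-2-(3-methylbuta-1,3-dien-1-yl)-1,3,2-dioxaborolane | C=C(C)/C=C/B1OC(C)(C)C(C)(C)O1
F2 | step 16 | tert-butyldimethyl{[(1E)-3-methylbuta-1,3-dien-1-yl]oxy}silane | C=C(C)/C=C/O[Si](C)(C)C(C)(C)C
F3 | step 16 | [(1S,2R,6R)-6-[2,4-bis(methoxymethoxy)phenyl]-2-{[tert-butyl(dimethyl)silyl]oxy}-4-methylcyclohex-3-en-1-yl][2-hydroxy-4-(methoxymethoxy)-3-(3-methylbut-2-en-1-yl)phenyl]methanone | CC(C)=CCc1c(OCOC)ccc(C(=O)[C@@H]2[C@H](O[Si](C)(C)C(C)(C)C)C=C(C)C[C@H]2c2ccc(OCOC)cc2OCOC)c1O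
F4 | step 16 | [(1S,2R,6R)-6-[2,4-bis(methoxymethoxy)phenyl]-2-hydroxy-4-methylcyclohex-3-en-1-yl][2-hydroxy-4-(methoxymethoxy)-3-(3-methylbut-2-en-1-yl)phenyl]methanone | CC(C)=CCc1c(OCOC)ccc(C(=O)[C@@H]2[C@H](O)C=C(C)C[C@H]2c2ccc(OCOC)cc2OCOC)c1O
F5 | step 18 | (2E)-1-{2,4-bis(methoxymethoxy)-3-[(1E)-3-methylbuta-1,3-dien-1-yl]phenyl}-3-[4-(methoxymethoxy)phenyl]prop-2-en-1-one | C=C(C)/C=C/c1c(OCOC)ccc(C(=O)/C=C/c2ccc(OCOC)cc2)c1OCOC
F6 | step 18 | (2E)-1-{3-[(1S,5R,6S)-5-[2,4-bis(methoxymethoxy)phenyl]-6-[2-hydroxy-4-(methoxymethoxy)-3-(3-methylbut-2-en-1-yl)benzoyl]-3-methylcyclohex-2-en-1-yl]-2,4-bis(methoxymethoxy)phenyl}-3-[4-(methoxymethoxy)phenyl]prop-2-en-1-one | CC(C)=CCc1c(OCOC)ccc(C(=O)[C@@H]2[C@@H](c3c(OCOC)ccc(C(=O)/C=C/c4ccc(OCOC)cc4)c3OCOC)C=C(C)C[C@H]2c2ccc(OCOC)cc2OCOC)c1O
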